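(Readings and results are simulated on assumed constants, noise included.)

| setting | south-east | east | north-east | spring | dawn | midnight |
|---|---|---|---|---|---|---|
| starting material | 1 M | 1 M | 1.5 M | 1.0 M | 1.0 M | 1.0 M |
| second substrate | 0.67 equiv | 1.5 equiv | 1 equiv | 1.00 equiv | 1.00 equiv | 1.00 equiv |
| third substrate | 1 equiv | 1 equiv | 1 equiv | 1.00 equiv | 1.00 equiv | 1.00 equiv |
| gas | 200 mM (held) | 200 mM (held) | 200 mM (held) | 200 mM (held) | 200 mM (held) | 200 mM (held) |
| temperature | 105 °C | 125 °C | 105 °C |  | 140 °C | 110 °C |
| remark | run made earlier | run made earlier | run made earlier | at 140 °C until 1.0 h, from then on at 110 °C |  |  |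
| time |  |  |  | 80 min | 80 min | 80 min |

- south-east (time / min: target / %): 50.0: 38.5; 150: 61.5; 240: 62.4; 360: 62.4; 480: 62.4
- east (time / min: target / %): 40.0: 20.1; 80.0: 31.6; 120: 34.9; 180: 35.1
- north-east (time / min: target / %): 120: 40.2; 240: 45.4; 360: 46.7; 480: 46.1

(standard deviation of a reading: 0.5 percentage points)

- which flask leads in amount of target, in percent of the starting material charged ("all alike" within 1.5 percentage points) (spring / dawn / midnight / all alike)
- how much target is there at the end, in percent of the starting material charged: spring
- how much target is there at the end, in percent of the starting material charged: dawn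
- how much target is there at the end, in percent of the starting material charged: midnight

- at the start none of the gas is in solution

The amounts came first: south-east levelled at 62.4% of the starting material charged, east at 35.1%, north-east at 46.1%. I turned each last reading into a loss ratio: the part of the starting material charged that did not end as target, per part that did.

| run | last target | loss ratio |
|---|---|---|
| south-east | 62.4% | 0.603 |
| east | 35.1% | 1.85 |
| north-east | 46.1% | 1.17 |

South-east and north-east shared a bath, so I compared them. They gave 1.63 for the charge exponent, the power of the starting concentration that the loss ratio follows, an apparent order. South-east and east shared a starting concentration, and east, hotter, had 3.07 times the ratio. Both comparisons also moved the second substrate, and I let that pass.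

I spread that factor evenly over the degrees. The new flasks had the starting concentration of south-east, so the charge factor was 1.00, and I reckoned on from south-east by temperature. Midnight came to a ratio of 0.798, a plateau of 55.6%. Dawn came to 4.29, a plateau of 18.9%.

The weak link was the stop, since a plateau need not be reached by 80 min. South-east, at 38.5% after 50.0 min, showed a time constant of 52.1 min. Midnight would then stand at 78.5% of its plateau, so I wrote 43.7%. East was already at 90.0% of its plateau by 80.0 min, and dawn was hotter, so I left 18.9% for dawn and set spring level with it.

The forecast also put midnight first, with 50%, then spring at 30% and dawn at 29%, on the ground that “something is being lost to a competing process”. My figures stood lower for midnight and for dawn.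

Midnight led with 47.6%, against 23.7% for dawn and 23.3% for spring. At its stop midnight still held 14% of its starting material, and after 800 min it gave 55.8%.

    starting material + target → side product (k = 0.0210 M⁻¹ min⁻¹, Ea = 91.0 kJ mol⁻¹)
    second substrate + reagent → second product (k = 0.420 M⁻¹ min⁻¹, Ea = 77.0 kJ mol⁻¹)
    third substrate + reagent → third product (k = 0.0310 M⁻¹ min⁻¹, Ea = 80.0 kJ mol⁻¹)
    starting material + reagent → target (k = 0.280 M⁻¹ min⁻¹, Ea = 86.0 kJ mol⁻¹)
    gas ⇌ reagent, rate k5*(csat - [reagent]) (kL = 0.170 min⁻¹)
    (constants at 110 °C)

The loss ratio of spring was 3.29. Scaled with the charge exponent 1.63 to the same flask at 0.25 M, it became 0.341, which means 74.6% target. That flask gave 73.8%.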